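## Analysis of the target

The target 11 is an open-chain diester, C22H28O7, whose only ring is the 3,4,5-trimethoxyphenyl ring (ring A). Its single stereocentre is C1, an (S)-configured methine that carries ring A, the vinyl group C2=C3 and the acyloxy oxygen O1. No second stereocentre exists to relay from, so the configuration must come from a reagent or a catalyst. The feature on which the plan rests is the O1–C1 bond: C1 is the branched terminus of a 1-arylallyl unit (C1–C2=C3 with ring A on C1), which is exactly what a metal π-allyl substitution delivers at the substituted end. C1 is at once benzylic, allylic and O-acylated, so it ionises easily and can slide by 1,3-acyloxy shift to the conjugated, achiral cinnamyl isomer, the thermodynamic sink. The acyl part holds two trisubstituted enoates, C2′=C3′ of the inner 2-(acyloxymethyl)but-2-enoate and C2″=C3″ of the outer angelate, both in the less stable Z geometry (β-methyl cis to the carbonyl). Both relax to E once the carbonyl is activated next to a nucleophilic catalyst, and the inner CH2–O bond is an activated allylic ester open to SN2′ attack. The difficulty is therefore not size but making C1 as one enantiomer and joining two labile halves without strong acid, strong base or an activated acyl form of the inner acid.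

## Retrosynthetic reasoning

**Cut 1, O1–C1 of 11.** The bond between the carboxylate oxygen and the stereogenic carbon is cut, not the acyl–oxygen bond next to it. This leads to the achiral (E)-cinnamyl carbonate 3 and the complete acid 10. Cutting here means one operation joins the two halves, creates C1 and sets its configuration. The carboxyl group of 10 reacts as a nucleophile and is never activated, so both Z-enoates are spared. The forward reaction has to attack the aryl-bearing allyl terminus (branched, not linear), choose one enantioface, and leave both the product and the inner allylic ester of 10 un-ionised.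

**Cut 2, the outer acyl–O bond of 10.** Acid 10 is traced to its tert-butyl ester 9, and 9 to the primary allylic alcohol 7 and anhydride 8. The cut is made here because the alcohol is unhindered, so acyl transfer from 8 to its alkoxide is fast and needs no nucleophilic catalyst. The tert-butyl group is chosen because it survives alkoxide chemistry and leaves under conditions that contain neither nucleophile nor base.

**Cut 3, C2′–CH2 and C3′–H of 7.** Alcohol 7 is opened to the ynoate 4, a hydride and the one-carbon electrophile 5, by way of the α-metalated enoate 6. This three-component reductive aldol builds the trisubstituted alkene and sets its Z geometry kinetically in the same step. An olefination would have to fight the preference for E, and a Morita–Baylis–Hillman adduct rearranges to the wrong geometry.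

**Cut 4, functional-group steps to 3.** Carbonate 3 comes from alcohol 2 by O-acylation, and 2 from the commercial ester 1 by 1,2-reduction. The E geometry is bought, and no stereochemical task remains on this side.

## Alternatives that were turned down

**Alternative 1:** The textbook disconnection is the acyl–O1 bond. (1S)-1-(3,4,5-Trimethoxyphenyl)prop-2-en-1-ol A1, made by catalytic enantioselective vinyl addition to 3,4,5-trimethoxybenzaldehyde A2, would be acylated with carboxyl-activated 10. It was turned down for three reasons.
- The stereocentre costs its own asymmetric step starting from A2, and the free carbinol A1 is as ionisable as the target.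
- Activating 10, an α-branched (Z)-enoic acid, exposes its β-carbon to reversible addition by the acyl-transfer catalyst, which relays Z to E. The slow acylation of the hindered secondary alcohol A1 gives that process time.
- The union and the stereocentre become two separate events, and the route is longer.

It is kept only as the fallback for the key step.

**Alternative 2:** The same O1–C1 bond could be formed by hydro-acyloxylation. Acid 10 would add across the terminal double bond of 1,2,3-trimethoxy-5-(propa-1,2-dien-1-yl)benzene A3 under [Rh(cod)Cl]2 with a chiral diphosphine. The step is atom-economic, but A3 needs several steps from A2, and an aryl allene such as A3 oligomerises readily. Regio- and enantiocontrol of this reaction type rest on alkyl-substituted allenes. Here the rhodium allyl formed from A3 is conjugated with ring A, which favours attack at the unsubstituted terminus. Rhodium hydride species would also be a standing threat to both Z-enoates.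

**Alternative 3:** O1–C1 could be made from C1–H by allylic C–H acyloxylation of elemicin A4 with 10, using Pd(OAc)2, a sulfoxide ligand and a quinone oxidant. This would be a single step from the commercial phenylpropene A4. With an allylarene such as A4, however, the palladium allyl is attacked at the unsubstituted terminus, or the acyloxy group at C1 is relayed by 1,3-shift into conjugation with ring A. No dependable enantiocontrol exists for an intermolecular branched C–H acyloxylation, and a large excess of the precious acid 10 over A4 would be needed.

Key step: step 6

Assumption: 4, 8 and both antipodes of the phosphoramidite ligand of step 6 are taken as catalogue compounds, and 5 is used as a THF solution of the monomer obtained by thermal cracking of paraformaldehyde.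

## Route

**Step 1**
Reactants: 1 methyl (2E)-3-(3,4,5-trimethoxyphenyl)prop-2-enoate
Product: 2 (2E)-3-(3,4,5-trimethoxyphenyl)prop-2-en-1-ol
Conditions: i-Bu2AlH (2.5 equiv), CH2Cl2, −78 °C to 0 °C; aq. sodium potassium tartrate
Reagents that add atoms: none
Why: 1,2-Reduction of a cinnamate ester by an aluminium hydride at low temperature should give the allylic alcohol without touching the conjugated E double bond.

**Step 2**
Reactants: 2 (2E)-3-(3,4,5-trimethoxyphenyl)prop-2-en-1-ol
Product: 3 methyl (2E)-3-(3,4,5-trimethoxyphenyl)prop-2-en-1-yl carbonate
Conditions: ClCO2Me (1.3 equiv), pyridine (2 equiv), CH2Cl2, 0 °C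
Reagents that add atoms: methyl chloroformate, COC(=O)Cl
Why: O-Acylation of a primary alcohol with a chloroformate should install the leaving group; on ionisation it breaks down to carbon dioxide and methoxide, so the later substitution cannot run backwards through it.

**Step 3**
Reactants: 4 tert-butyl but-2-ynoate; 5 formaldehyde
Product: 7 tert-butyl (2Z)-2-(hydroxymethyl)but-2-enoate, via vinylalane 6 (not isolated)
Conditions: i-Bu2AlH (1.2 equiv), N-methylmorpholine N-oxide (1.2 equiv), THF, 0 °C; 4, 0 °C; then 5 (THF solution, 3 equiv), −78 °C to 0 °C; aq. sodium potassium tartrate
Reagents that add atoms: none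
Why: Three-component reductive aldol (hydroalumination–aldol, the vinylalumination route to β-substituted Morita–Baylis–Hillman-type adducts): syn delivery of hydride to C3′ should give the α-aluminated enoate 6 (in equilibrium with its aluminium allenolate), which 5 attacks at C2′ from the side of the β-hydrogen. The β-methyl therefore ends cis to the ester (Z), and the tert-butyl ester resists 1,2-reduction.

**Step 4**
Reactants: 7 tert-butyl (2Z)-2-(hydroxymethyl)but-2-enoate; 8 angelic anhydride [(2Z)-2-methylbut-2-enoic anhydride]
Product: 9 tert-butyl (2Z)-2-({[(2Z)-2-methylbut-2-enoyl]oxy}methyl)but-2-enoate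
Conditions: LiN(SiMe3)2 (1.05 equiv), THF, −78 °C; then 8 (1.2 equiv), −78 °C to 0 °C; aq. NH4Cl
Reagents that add atoms: none
Why: Acylation of a lithium alkoxide by the anhydride (stereoconservative angeloylation) needs no nucleophilic acyl-transfer catalyst, so the reversible β-addition that relays angelate to tiglate should have no carrier; the hindered tert-butyl ester is inert to the alkoxide.

**Step 5**
Reactants: 9 tert-butyl (2Z)-2-({[(2Z)-2-methylbut-2-enoyl]oxy}methyl)but-2-enoate
Product: 10 (2Z)-2-({[(2Z)-2-methylbut-2-enoyl]oxy}methyl)but-2-enoic acid
Conditions: CF3CO2H–CH2Cl2 (1:4), 0 °C to rt; evaporation with toluene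
Reagents that add atoms: none
Why: Acidolysis of a tert-butyl ester by alkyl–oxygen cleavage should free the acid with no nucleophile or base present; both enoates are electron-poor and should resist protonation at C3′ and C3″, and the inner allylic ester cannot ionise to a cation destabilised by the carboxyl group.

**Step 6**
Reactants: 3 methyl (2E)-3-(3,4,5-trimethoxyphenyl)prop-2-en-1-yl carbonate; 10 (2Z)-2-({[(2Z)-2-methylbut-2-enoyl]oxy}methyl)but-2-enoic acid
Product: 11 (1S)-1-(3,4,5-trimethoxyphenyl)prop-2-en-1-yl (2Z)-2-({[(2Z)-2-methylbut-2-enoyl]oxy}methyl)but-2-enoate
Conditions: [Ir(cod)Cl]2 (2 mol %), O,O′-[(S)-1,1′-binaphthyl-2,2′-diyl] N,N-bis[(S)-1-phenylethyl]phosphoramidite (4 mol %), 1,5,7-triazabicyclo[4.4.0]dec-5-ene (8 mol %), THF, rt, 2 h; then 3 (1.0 equiv), 10 (1.3 equiv), THF, rt, stopped at full conversion of 3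
Reagents that add atoms: none
Why: The cyclometalated monovalent iridium–phosphoramidite complex should ionise 3 to a cationic (π-allyl)iridium species (trivalent iridium) with loss of carbon dioxide and methoxide; the methoxide deprotonates 10, and the carboxylate attacks the aryl-bearing allyl terminus from the face opposite the metal. The closest known reaction type is the iridium-catalysed enantioselective allylic esterification of cinnamyl-type carbonates with carboxylates, with the analogous etherification and amination behind it. No ring is closed; the step forms the O1–C1 bond, joins the two halves and creates the only stereocentre. C1 is controlled by the catalyst alone: the ligand fixes which enantioface of the allyl terminus is open, and the (S,S,Sa) ligand is expected to give (S)-11 by analogy with the sense found for heteroatom nucleophiles on aryl-substituted allyl carbonates (the mirror-image ligand is equally available should the sense have to be inverted). Branched over linear selectivity is needed, and it should come from the intrinsic preference of this catalyst for the substituted terminus, reinforced by ring A. The product must not be re-ionised; a carboxylate is a poorer leaving group than the carbonate, the temperature is ambient, and the reaction is stopped when 3 is consumed. The inner allylic angelate should be ignored because its allyl unit is substituted at the central and terminal carbons, a pattern this catalyst does not accept. Both Z-enoates should survive because the carboxyl group acts only as a nucleophile and the excess of 10 removes methoxide as it forms.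

## Compound list

1 | methyl (2E)-3-(3,4,5-trimethoxyphenyl)prop-2-enoate | COC(=O)/C=C/c1cc(OC)c(OC)c(OC)c1 | starting material
2 | (2E)-3-(3,4,5-trimethoxyphenyl)prop-2-en-1-ol | OC/C=C/c1cc(OC)c(OC)c(OC)c1 | intermediate
3 | methyl (2E)-3-(3,4,5-trimethoxyphenyl)prop-2-en-1-yl carbonate | COC(=O)OC/C=C/c1cc(OC)c(OC)c(OC)c1 | intermediate
4 | tert-butyl but-2-ynoate | CC#CC(=O)OC(C)(C)C | starting material
5 | formaldehyde | C=O | starting material
6 | tert-butyl (2E)-2-[bis(2-methylpropyl)alumanyl]but-2-enoate (vinylalane) | C/C=C(/[Al](CC(C)C)CC(C)C)C(=O)OC(C)(C)C | intermediate
7 | tert-butyl (2Z)-2-(hydroxymethyl)but-2-enoate | C/C=C(/CO)C(=O)OC(C)(C)C | intermediate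
8 | angelic anhydride, (2Z)-2-methylbut-2-enoic anhydride | C/C=C(/C)C(=O)OC(=O)/C(C)=C\C | starting material
9 | tert-butyl (2Z)-2-({[(2Z)-2-methylbut-2-enoyl]oxy}methyl)but-2-enoate | C/C=C(/COC(=O)/C(C)=C\C)C(=O)OC(C)(C)C | intermediate
10 | (2Z)-2-({[(2Z)-2-methylbut-2-enoyl]oxy}methyl)but-2-enoic acid | C/C=C(/COC(=O)/C(C)=C\C)C(=O)O | intermediate
11 | (1S)-1-(3,4,5-trimethoxyphenyl)prop-2-en-1-yl (2Z)-2-({[(2Z)-2-methylbut-2-enoyl]oxy}methyl)but-2-enoate | C=C[C@H](OC(=O)/C(=C\C)COC(=O)/C(C)=C\C)c1cc(OC)c(OC)c(OC)c1 | target

## Step count and risk

Total step count: 6. Longest linear sequence: 4 (steps 3, 4, 5, 6); steps 1 and 2 form the second branch.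

**Step 6 (key step).** The most likely failure is re-entry of the product into the π-allyl manifold. The product is itself an allylic carboxylate on an electron-rich benzylic carbon, so the catalyst can ionise it again; this erodes the enantiomeric purity and drains the branched ester into the conjugated linear isomer. A second process is protonolysis of the cyclometalated catalyst by free 10, which would stall the reaction. The fallback changes the bond formed, from O1–C1 to acyl–O1, and sets the stereocentre by reagent control. It sets out from 2. Sharpless epoxidation (Ti(OiPr)4, D-(−)-diethyl tartrate, t-BuOOH, 4 Å molecular sieves, CH2Cl2, −20 °C) should give [(2R,3R)-3-(3,4,5-trimethoxyphenyl)oxiran-2-yl]methanol F1. Iodination (I2, PPh3, imidazole) gives (2S,3R)-2-(iodomethyl)-3-(3,4,5-trimethoxyphenyl)oxirane F2. Reductive ring opening with Zn in ethanol at reflux gives (1S)-1-(3,4,5-trimethoxyphenyl)prop-2-en-1-ol F3; the former epoxide carbon bearing ring A is untouched and becomes C1, and this compound is identical with A1. Its lithium alkoxide (LiN(SiMe3)2, THF, −78 °C) is then acylated with (2Z)-2-({[(2Z)-2-methylbut-2-enoyl]oxy}methyl)but-2-enoic 2,4,6-trichlorobenzoic anhydride F4, made from 10 with 2,4,6-trichlorobenzoyl chloride and Et3N. The sequence comes back to the route at 11.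

**Step 3.** Geometric leakage is the main concern: the aluminium allenolate may equilibrate before the C–C bond forms and drift towards the more stable E isomer. Monomeric 5 may also polymerise or be reduced by residual hydride. The fallback fixes the geometry by a syn addition of tin hydride and sets out from 4. Syn-hydrostannation (Bu3SnH, Pd(PPh3)4, THF, rt) should give tert-butyl (2E)-2-(tributylstannyl)but-2-enoate F5. Iododestannylation with retention (I2, CH2Cl2, 0 °C) gives tert-butyl (2E)-2-iodobut-2-enoate F6. Stille coupling with (tributylstannyl)methanol (Pd(PPh3)4, dioxane, 80 °C) comes back to the route at 7.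

**Step 4.** The risk is a relay of Z to E in the acyl donor or in the product by reversible conjugate addition of the amide base or of liberated angelate, together with oxa-Michael oligomerisation of the alkoxide. The fallback turns the polarity of the bond formation around. It sets out from 7: Mitsunobu esterification with angelic acid (PPh3, diisopropyl azodicarboxylate, THF, 0 °C) lets the angelate act as nucleophile on the activated primary allylic carbon, so no electrophilic angeloyl species exists. It comes back at 9 and makes no new compound, F0.

**Step 5.** Prolonged exposure of two Z-enoates and an allylic ester to strong acid may cause Z to E equilibration or acid-catalysed 1,3-shift of the angelate. The fallback removes the tert-butyl group before the angelate is present and sets out from 7. Acidolysis (CF3CO2H, CH2Cl2, 0 °C) gives (2Z)-2-(hydroxymethyl)but-2-enoic acid F7. Double acylation (LiN(SiMe3)2, 2.1 equiv, then 8, 2.3 equiv, THF, −78 °C to 0 °C) gives (2Z)-2-({[(2Z)-2-methylbut-2-enoyl]oxy}methyl)but-2-enoic (2Z)-2-methylbut-2-enoic anhydride F8. Selective hydrolysis of the anhydride linkage (aq. NaHCO3, THF, rt) comes back to the route at 10.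

## Further compounds

F1 | step 6 | [(2R,3R)-3-(3,4,5-trimethoxyphenyl)oxiran-2-yl]methanol | OC[C@H]1O[C@@H]1c1cc(OC)c(OC)c(OC)c1
F2 | step 6 | (2S,3R)-2-(iodomethyl)-3-(3,4,5-trimethoxyphenyl)oxirane | IC[C@H]1O[C@@H]1c1cc(OC)c(OC)c(OC)c1
F3 | step 6 | (1S)-1-(3,4,5-trimethoxyphenyl)prop-2-en-1-ol | C=C[C@H](O)c1cc(OC)c(OC)c(OC)c1
F4 | step 6 | (2Z)-2-({[(2Z)-2-methylbut-2-enoyl]oxy}methyl)but-2-enoic 2,4,6-trichlorobenzoic anhydride | C/C=C(/COC(=O)/C(C)=C\C)C(=O)OC(=O)c1c(Cl)cc(Cl)cc1Cl
F5 | step 3 | tert-butyl (2E)-2-(tributylstannyl)but-2-enoate | C/C=C(/[Sn](CCCC)(CCCC)CCCC)C(=O)OC(C)(C)C
F6 | step 3 | tert-butyl (2E)-2-iodobut-2-enoate | C/C=C(/I)C(=O)OC(C)(C)C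
F0 | step 4 | none | none
F7 | step 5 | (2Z)-2-(hydroxymethyl)but-2-enoic acid | C/C=C(/CO)C(=O)O
F8 | step 5 | (2Z)-2-({[(2Z)-2-methylbut-2-enoyl]oxy}methyl)but-2-enoic (2Z)-2-methylbut-2-enoic anhydride | C/C=C(/COC(=O)/C(C)=C\C)C(=O)OC(=O)/C(C)=C\C
A1 | alternative 1 | (1S)-1-(3,4,5-trimethoxyphenyl)prop-2-en-1-ol | C=C[C@H](O)c1cc(OC)c(OC)c(OC)c1
A2 | alternative 1 | 3,4,5-trimethoxybenzaldehyde | O=Cc1cc(OC)c(OC)c(OC)c1
A3 | alternative 2 | 1,2,3-trimethoxy-5-(propa-1,2-dien-1-yl)benzene | C=C=Cc1cc(OC)c(OC)c(OC)c1
A4 | alternative 3 | elemicin, 1,2,3-trimethoxy-5-(prop-2-en-1-yl)benzene | C=CCc1cc(OC)c(OC)c(OC)c1
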